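I could not integrate green, grey and red by hand, since I had neither the list of steps nor their constants, but the questions concern where G ends up, not when.

| setting | summer | dusk | dawn | green | grey | red |
|---|---|---|---|---|---|---|
| G | 0.14 M | 0.14 M | 0.14 M | 0.14 M | 0.14 M | 0.14 M |
| J | 0.28 M | 0.28 M | 0.56 M | 0.280 M | 0.280 M | 0.280 M |
| Z | 0.35 M | 0.52 M | 0.70 M | 0.700 M | 0.700 M | 0.700 M |
| temperature | 20 °C | 50 °C | 20 °C | 25 °C | 50 °C | 75 °C |
| remark | run made earlier | run made earlier | run made earlier |  |  |  |
| time |  |  |  | 2.0 h | 2.0 h | 2.0 h |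

summer run (percent of the G charged)

| time / h | D / % | E / % | Q / % | G / % |
|---|---|---|---|---|
| 0.500 | 14.6 | 34.7 | 35.3 | 15.0 |
| 1.00 | 32.0 | 38.5 | 26.3 | 3.4 |
| 1.33 | 38.8 | 41.0 | 20.2 | 1.1 |
| 2.00 | 48.2 | 41.3 | 9.9 | 0.4 |
| 2.50 | 51.4 | 41.6 | 6.2 | 0 |

dusk run (percent of the G charged)

| time / min | D / % | E / % | Q / % | G / % |
|---|---|---|---|---|
| 8.00 | 29.5 | 65.6 | 3.5 | 1.6 |
| 20.0 | 32.6 | 67.3 | 0.8 | 0 |
| 25.0 | 32.6 | 67.6 | 0 | 0.5 |
| 40.0 | 31.8 | 66.7 | 0 | 1.2 |

dawn run (percent of the G charged)

| time / h | D / % | E / % | Q / % | G / % |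
|---|---|---|---|---|
| 0.200 | 6.6 | 31.8 | 44.0 | 18.3 |
| 0.333 | 12.7 | 36.7 | 44.2 | 7.4 |
| 0.667 | 25.8 | 38.8 | 35.3 | 0.8 |
| 1.33 | 42.6 | 39.8 | 17.2 | 0.2 |
| 2.50 | 54.7 | 40.5 | 5.0 | 0.4 |

(standard deviation of a reading: 0.5 percentage points)

- which of these there is most of at the end, counted by the G in it, green (Q / D / G / E)
- which of these there is most of at the end, counted by the G in it, grey (Q / D / G / E)
- which of these there is most of at the end, counted by the G in it, red (Q / D / G / E)
- how much there is at the end of the one of these that leads, in percent of the G charged: green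
- how much there is at the end of the one of these that leads, in percent of the G charged: grey
- how much there is at the end of the one of these that leads, in percent of the G charged: red

G left by two routes: with Z to E, and with J to Q, which went on to D. E stayed put in summer, reading 41.0 % at 1.33 h and 41.6 % at 2.50 h while Q fell. Dividing one rate of formation by the other removes time:

d(E)/d(Q + D) = s · Z/J

Here s, the selectivity factor, is the E made per Q + D made, for each unit of Z/J. I read it from the last readings, with charged Z/J:

summer: s = 0.578; dawn: s = 0.543; dusk: s = 1.12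

Summer at 20 °C and dusk at 50 °C gave an excess activation energy:

17.3 kJ/mol

green: s = 0.651; grey: s = 1.12; red: s = 1.77

In summer G was down to 15.0 % by 0.500 h, and these flasks hold more Z than summer and are warmer, so I took G as consumed by 2.0 h. With Z/J at 2.50, E's share is r/(1 + r), where r = s · Z/J:

green: 61.9 %; grey: 73.6 %; red: 81.6 %

The weak link was charged Z/J. Summer and dawn share that ratio, yet their s differed by 0.0351, summer's being the higher. So I replaced it with the mean Z/J while G was being used, taking off half of what each route had consumed: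

summer: s = 0.539; dawn: s = 0.523; dusk: s = 1.13

green, from summer and dusk: s = 0.616

This s at green's temperature, E made per Q + D made for each unit of Z/J, is what I carried. With mean Z/J it gave green r = 1.60, so E's share came to 61.5 %.

The forecast named E in all three, at 61 %, 73 % and 82 %, adding: “Z-dependence is inferred, not directly tested.” My grey stood 0.60 percentage points above it.

E led in each flask, at 61.9 % in green, 74.7 % in grey and 84.3 % in red.

    G + J → Q (k = 0.281 /M/min, Ea = 45.0 kJ/mol)
    Z + J → L (k = 0.0428 /M/min, Ea = 78.0 kJ/mol)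
    G + Z → E (k = 0.140 /M/min, Ea = 65.0 kJ/mol)
    Q → D (k = 0.0294 /min, Ea = 81.0 kJ/mol)
    J ⇌ X (K = 0.135, k = 0.0774 /min, Ea = 92.0 kJ/mol, ΔH = −52.0 kJ/mol)
    (constants at 25 °C)

Green ended with E over Q + D at 1.63, against 1.60 from s, and this whole-run ratio stood higher than the 1.2 at which G went into E per G into Q at green's start. Taken to a neighbour of green with Z at 2.8 M, s gave 86.0 %, and that flask ended with E at 87.1 %.

The runs come from a simulation from invented constants; the scatter is artificial.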